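The numbers in the tables come from a simulation on assumed constants, noise included.

In a one-step world of target and isomer of the product, the share s of target in that pair relaxes to a fixed value, and c(isomer) stands still exactly when s has that value. The list of suspects gives the isomer no other step, so the rule carries over to the real flask: while c(isomer) falls, s lies below that value.

| flask | starting material | reagent | second substrate | remark | time |
|---|---|---|---|---|---|
| theta | 0.020 M | 1.5 equiv | 5 equiv | run made earlier |  |
| gamma | 0.020 M | 0.75 equiv | 5 equiv | run made earlier |  |
| delta | 0.020 M | 3 equiv | 5 equiv | run made earlier |  |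
| Tuesday's | 0.020 M (in portions, 5, over 2.5 h) | 1.50 equiv | 5.00 equiv | first portion at the start, last at 2.5 h | 3.0 h |
| Monday's | 0.020 M | 1.50 equiv | 5.00 equiv | everything together at the start | 3.0 h |
| Wednesday's | 0.020 M | 1.50 equiv | 5.00 equiv (fed, over 2.5 h) | all else is in the flask from the start; the feed brings no volume worth counting | 3.0 h |
| Saturday's | 0.020 M (fed, over 2.5 h) | 1.50 equiv | 5.00 equiv | all else is in the flask from the start; the feed brings no volume worth counting | 3.0 h |

theta run (percent of the starting material charged)

| time / min | target / % | isomer of the product / % |
|---|---|---|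
| 8.00 | 30.9 | 0.9 |
| 15.0 | 24.4 | 1.7 |
| 25.0 | 17.3 | 2.0 |
| 40.0 | 10.3 | 1.8 |
| 60.0 | 5.4 | 2.5 |
| 120 | 1.0 | 2.2 |

gamma run (percent of the starting material charged)

| time / h | target / % | isomer of the product / % |
|---|---|---|
| 0.250 | 13.5 | 0.6 |
| 0.667 | 4.9 | 2.6 |
| 1.33 | 0.7 | 0.5 |
| 2.00 | 0.4 | 0.7 |
| 3.00 | 0.5 | 0.3 |
| 4.00 | 0.5 | 0 |

delta run (percent of the starting material charged)

| time / h | target / % | isomer of the product / % |
|---|---|---|
| 0.250 | 40.2 | 2.0 |
| 0.667 | 21.3 | 4.1 |
| 1.33 | 9.1 | 4.5 |
| 2.00 | 4.0 | 4.5 |
| 3.00 | 2.3 | 3.4 |
| 4.00 | 0.7 | 1.6 |

(each reading ± 0.5 percentage points)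

1. the best flask by share of target in target plus isomer of the product; "all alike" if 1.5 percentage points covers them all (Tuesday's / Monday's / Wednesday's / Saturday's / all alike)
2. share of target in target plus isomer of the product at the end, Tuesday's
3. share of target in target plus isomer of the product at the end, Monday's
4. share of target in target plus isomer of the product at the end, Wednesday's
5. share of target in target plus isomer of the product at the end, Saturday's

The delta readings first reach their isomer top at 1.33 h, where they give s = 66.9%. This pair of readings, each scattered by 0.5 percentage points, is my estimate of the crossing share, the share at the isomer's maximum, and I took that estimate as my upper bound.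

For a lower bound I reckoned the drained end. The theta target decays at a pseudo-first-order rate of 2.01 /h, and the delta isomer falls at 0.517 /h, which is slower. I took this as the isomer's return to target. If binding is instant, target holds a part 26.9% of the surviving reagent, as read at 8.00 min. The returning isomer then sustains s = 8.52%.

Monday's, Tuesday's and Saturday's have 6.03 target lifetimes of burning by 3.0 h. Wednesday's has 1.01 after its feed stops, which is fewer. So I ranked Wednesday's first, between the bounds, and the others nearer the floor.

The forecast, “slow feed keeps reagent alive”, named Wednesday's with 40%, and 29%, 13% and 31% for Tuesday's, Monday's and Saturday's, all inside my bracket.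

The flasks gave 28.0% for Wednesday's, the highest, then 22.2% for Saturday's, 19.2% for Tuesday's and 17.9% for Monday's, so Wednesday's stands first and inside the bracket.

    starting material + reagent ⇌ target (K = 32.0 /M, k = 7.10 /M/min)
    second substrate + reagent → second product (k = 0.790 /M/min)
    target ⇌ isomer of the product (K = 0.450, k = 0.00380 /min)

In Wednesday's the isomer fell from 5.70% at 2.50 h to 4.70% at 3.00 h, and the share stood below the crossing share, as the rule requires. The crossing share contains no concentration, so I carried it unchanged to a neighbouring flask, Wednesday's with 0.0050 M of starting material. At 3.00 h that flask held 4.51% target and 3.40% isomer, which gives 57.1%, under my estimated bound by 9.8 points. It still held 19% of its reagent, against 1.7% in Wednesday's.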